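Ring A is disconnected at C1–C2 and C3–C4 (labdane numbering), which excises the C2–C3 ethano bridge as vinyltriphenylphosphonium bromide. The key step exploits two features. C4 is a quaternary carbon carrying the oxygenated C19, so it is the opened form of a 2-methyloxirane that Cp2TiCl converts into a tertiary radical. C1 is a methylene on the quaternary C10, so it is a former formyl group. In one operation the radical adds to the vinylphosphonium salt, the adduct is reduced to an ylide, and intramolecular Wittig olefination closes ring A, sets C4 and frees the C19 hydroxyl. The precursor is a ring B cyclohexenone from (R)-carvone bearing the formyl group on C10 and the oxirane on C5.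

Key step: step 5

Remark on the chemistry: atoms are named by labdane numbering (C19 = acetoxymethyl carbon on C4, C20 = methyl on C10); 7 is carried as a mixture of oxirane epimers and 13 as a mixture of C8 epimers, because both centres are erased in the following step.

Step 1
Reactants: 1 (R)-(−)-carvone
Product: 3 (5R,6S)-6-methylcarvone, via lithium dienolate 2 (not isolated)
Conditions: LDA, THF, −78 °C; MeI, −78 to 0 °C
Reagents that add atoms: iodomethane, CI
Why: Kinetic α'-deprotonation of the enone gives the cross-conjugated dienolate 2, whose C-methylation (enolate alkylation) should occur mainly anti to the C5 isopropenyl group, a centre that is re-enolised in step 2.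

Step 2
Reactants: 3 (5R,6S)-6-methylcarvone
Product: 5 6-(hydroxymethyl)-6-methylcarvone (CH2OH trans and CH3 cis to isopropenyl), via lithium enolate 4 (not isolated)
Conditions: LDA, THF, −78 °C; CH2O (g), −78 °C; AcOH
Reagents that add atoms: formaldehyde, C=O
Why: The tetrasubstituted lithium enolate 4 should add to monomeric formaldehyde (aldol hydroxymethylation) on the face anti to the adjacent isopropenyl group, which sets the quaternary C10 with C1 trans and C20 cis to the C5 substituent, and the cold acidic quench suppresses retro-aldol cleavage.

Step 3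
Reactants: 5 6-(hydroxymethyl)-6-methylcarvone
Product: 6 1,3-dimethyl-2-oxo-6-(prop-1-en-2-yl)cyclohex-3-ene-1-carbaldehyde (formyl trans to isopropenyl)
Conditions: Dess–Martin periodinane, CH2Cl2, 0 °C to rt
Reagents that add atoms: none
Why: Dess–Martin oxidation converts the neopentyl primary alcohol into the aldehyde under non-basic conditions that the non-enolisable but deformylation-prone β-keto aldehyde should tolerate.

Step 4
Reactants: 6 keto aldehyde
Product: 7 1,3-dimethyl-6-(2-methyloxiran-2-yl)-2-oxocyclohex-3-ene-1-carbaldehyde (both oxirane epimers)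
Conditions: DMDO, acetone, 0 °C
Reagents that add atoms: dimethyldioxirane, CC1(C)OO1
Why: The electrophilic dioxirane should epoxidise the electron-rich 1,1-disubstituted alkene much faster than the electron-poor enone alkene or the aldehyde C–H (dioxirane epoxidation), and no facial control is needed because C4 becomes a planar radical in step 5.

Step 5
Reactants: 7 epoxy keto aldehyde; 8 vinyltriphenylphosphonium bromide
Product: 11 19-hydroxy-11,12,13,14,15,16-hexanorlabda-1,7-dien-9-one, via titanoxy radical 9 (not isolated), via phosphonium ylide 10 (not isolated)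
Conditions: Cp2TiCl (2.5 equiv, pre-formed THF solution, slow addition), 8 (4 equiv), THF/CH2Cl2, 0 °C to rt; aq. NaH2PO4
Reagents that add atoms: vinyltriphenylphosphonium bromide (8), C=C[P+](c1ccccc1)(c1ccccc1)c1ccccc1.[Br-]
Why: Proposed new method: Cp2TiCl (trivalent titanium) opens the oxirane of either epimer of 7 homolytically at its more substituted carbon to give the tertiary β-titanoxy radical 9 at C4, whose Giese addition to the CH2 terminus of 8 forms C3–C4, and a second Cp2TiCl reduces the resulting electrophilic α-phosphonio radical to the non-stabilised ylide 10, which forms C1=C2 by intramolecular Wittig olefination of the C10 formyl group with loss of Ph3PO. The closest known reaction types are the titanocene-mediated reductive epoxide opening with Giese trapping by electron-poor alkenes (Nugent–RajanBabu reaction) and the radical addition to vinylphosphonium salts followed by one-electron reduction to the ylide and Wittig olefination, which have not been combined. Ring A is closed in the Wittig event by 6-exo-trig attack of the ylide carbon C2 on the aldehyde carbon C1 (oxaphosphetane formation and cycloreversion), which can only give the cis ring alkene, whereas the radical C–C bond formation is intermolecular. The only new stereocentre, C4, is set in the Giese addition under control of C5 and C10: the bulky CH2O[Ti] group should eclipse the C5–H bond, the small methyl group then lies between C6 and C10, and the acceptor adds anti to the quaternary C10 (the same face is open if the titanium alkoxide is held as a hemiacetalate on the C1 aldehyde), which should place C19 on the β face syn to C20. The step needs capture of 9 by 8 to outrun its collapse with Cp2TiCl or its attack on the C1 carbonyl, which the excess of the strongly electron-poor acceptor and the slow addition of Cp2TiCl should secure, and it needs the ylide to choose the aldehyde over the C9 ketone, which is secured because closure at C9 would give a bridgehead alkene.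

Step 6
Reactants: 11 hydroxy dienone
Product: 12 19-acetoxy-11,12,13,14,15,16-hexanorlabda-1,7-dien-9-one
Conditions: Ac2O, pyridine, DMAP (cat.), CH2Cl2, rt
Reagents that add atoms: acetic anhydride, CC(=O)OC(C)=O
Why: DMAP-catalysed acylation should esterify the primary neopentyl alcohol without affecting the enone or the ring A alkene.

Step 7
Reactants: 12 acetoxy dienone
Product: 13 19-acetoxy-11,12,13,14,15,16-hexanorlabdan-9-one (C8 epimers)
Conditions: H2 (1–3 atm), Pd/C, EtOAc, rt
Reagents that add atoms: none
Why: Heterogeneous catalytic hydrogenation should saturate both the cis-disubstituted C1=C2 alkene and the enone C7=C8 bond while sparing ketone and acetate, and the C8 configuration is irrelevant because C8 becomes sp2 in step 8.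

Step 8
Reactants: 13 saturated ketone
Product: 14 19-acetoxy-11,12,13,14,15,16-hexanorlabd-8-en-9-yl trifluoromethanesulfonate
Conditions: Tf2O, 2,6-di-tert-butyl-4-methylpyridine, CH2Cl2, 0 °C to rt
Reagents that add atoms: trifluoromethanesulfonic anhydride, O=S(=O)(OS(=O)(=O)C(F)(F)F)C(F)(F)F
Why: O-Triflation of the ketone and deprotonation by the hindered pyridine (enol triflate formation) can only proceed towards C8 because C10 is quaternary, which should give the tetrasubstituted C8=C9 enol triflate under conditions that spare the acetate.

Step 9
Reactants: 14 enol triflate; 15 tributyl(vinyl)stannane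
Product: 16 19-acetoxy-13,14,15,16-tetranorlabda-8,11-diene
Conditions: 15, Pd(PPh3)4 (cat.), LiCl, THF, reflux
Reagents that add atoms: tributyl(vinyl)stannane (15), C=C[Sn](CCCC)(CCCC)CCCC
Why: Stille coupling of the vinyl triflate (LiCl-assisted oxidative addition to zerovalent palladium, transmetalation, reductive elimination) should attach C11–C12 to C9 under neutral conditions compatible with the acetate.

Step 10
Reactants: 16 diene; 17 methyl but-2-ynoate
Product: 19 methyl (13E)-19-acetoxylabda-8,13-dien-15-oate, via alkylborane 18 (not isolated)
Conditions: 9-BBN dimer, 1,4-dioxane, 60 °C; then 17, CuOAc (cat.), P(OPh)3 (cat.), t-BuOK (cat.), t-BuOH, 40 °C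
Reagents that add atoms: methyl but-2-ynoate (17), CC#CC(=O)OC
Why: 9-BBN should hydroborate only the monosubstituted vinyl group at its terminus, and the copper-catalysed conjugate addition of alkylborane 18 to the alkynoate is a syn-carbocupration followed by stereoretentive protonation (formal syn-hydroalkylation), which places the alkyl chain trans to the ester and so sets the 13E geometry.

Compound list
1 | (R)-(−)-carvone | O=C1C(C)=CC[C@@H](C(C)=C)C1 | starting material
2 | lithium cross-conjugated dienolate of 1 | [Li]OC1=C[C@H](C(C)=C)CC=C1C | intermediate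
3 | (5R,6S)-6-methylcarvone (methyl trans to isopropenyl, major epimer) | O=C1C(C)=CC[C@@H](C(C)=C)[C@@H]1C | intermediate
4 | lithium enolate of 3 (tetrasubstituted) | [Li]OC1=C(C)[C@H](C(C)=C)CC=C1C | intermediate
5 | 6-(hydroxymethyl)-6-methylcarvone; CH2OH trans, CH3 cis to isopropenyl | O=C1C(C)=CC[C@@H](C(C)=C)[C@]1(C)CO | intermediate
6 | 1,3-dimethyl-2-oxo-6-(prop-1-en-2-yl)cyclohex-3-ene-1-carbaldehyde; formyl trans to isopropenyl | O=C1C(C)=CC[C@@H](C(C)=C)[C@]1(C)C=O | intermediate
7 | 1,3-dimethyl-6-(2-methyloxiran-2-yl)-2-oxocyclohex-3-ene-1-carbaldehyde; both oxirane epimers | O=C1C(C)=CC[C@@H](C2(C)CO2)[C@]1(C)C=O | intermediate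
8 | vinyltriphenylphosphonium bromide | C=C[P+](c1ccccc1)(c1ccccc1)c1ccccc1.[Br-] | starting material
9 | tertiary C4 radical with C19–O–TiCp2Cl (cyclopentadienyl rings drawn σ-bound) | O=C1C(C)=CC[C@@H]([C](C)CO[Ti](Cl)(C2C=CC=C2)C2C=CC=C2)[C@]1(C)C=O | intermediate
10 | C2 triphenylphosphonium ylide with quaternary C4, C19 titanium alkoxide and free C1 aldehyde | O=C1C(C)=CC[C@@H]([C@@](C)(CO[Ti](Cl)(C2C=CC=C2)C2C=CC=C2)CC=P(c2ccccc2)(c2ccccc2)c2ccccc2)[C@]1(C)C=O | intermediate
11 | 19-hydroxy-11,12,13,14,15,16-hexanorlabda-1,7-dien-9-one; trans-fused, 5α-H, 10β-CH3, 4β-CH2OH, 4α-CH3 | O=C1C(C)=CC[C@H]2[C@@](C)(CO)CC=C[C@]12C | intermediate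
12 | 19-acetoxy-11,12,13,14,15,16-hexanorlabda-1,7-dien-9-one | O=C1C(C)=CC[C@H]2[C@@](C)(COC(C)=O)CC=C[C@]12C | intermediate
13 | 19-acetoxy-11,12,13,14,15,16-hexanorlabdan-9-one; C8 epimers | O=C1C(C)CC[C@H]2[C@@](C)(COC(C)=O)CCC[C@]12C | intermediate
14 | 19-acetoxy-11,12,13,14,15,16-hexanorlabd-8-en-9-yl trifluoromethanesulfonate | FC(F)(F)S(=O)(=O)OC1=C(C)CC[C@H]2[C@@](C)(COC(C)=O)CCC[C@]12C | intermediate
15 | tributyl(vinyl)stannane | C=C[Sn](CCCC)(CCCC)CCCC | starting material
16 | 19-acetoxy-13,14,15,16-tetranorlabda-8,11-diene (9-vinyl diene) | C=CC1=C(C)CC[C@H]2[C@@](C)(COC(C)=O)CCC[C@]12C | intermediate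
17 | methyl but-2-ynoate | CC#CC(=O)OC | starting material
18 | 12-(9-borabicyclo[3.3.1]nonan-9-yl)-19-acetoxy-13,14,15,16-tetranorlabd-8-ene | C(CC1=C(C)CC[C@H]2[C@@](C)(COC(C)=O)CCC[C@]12C)B1C2CCCC1CCC2 | intermediate
19 | methyl (13E)-19-acetoxylabda-8,13-dien-15-oate; (4S,5R,10S) | COC(=O)/C=C(\C)CCC1=C(C)CC[C@H]2[C@@](C)(COC(C)=O)CCC[C@]12C | target

Total step count: 10. Longest linear sequence: 10 steps from (R)-carvone (1); 8, 15 and 17 are purchased.

Steps most likely to fail

Step 5 (proposed new method). Radical 9 may be intercepted by Cp2TiCl before it adds to 8, or may attack the C1 carbonyl. The α-phosphonio radical may not be reduced to the ylide. Facial selectivity at C4 may be poor. The fallback uses known chemistry and sets out from 6. Allylic hydroxylation of the isopropenyl methyl group (SeO2 cat., t-BuOOH, CH2Cl2) would give the 2-(hydroxymethyl)allyl keto aldehyde F1. Acetylation (Ac2O, pyridine) would give the allylic acetate F2. A hydrogen-atom-transfer radical–polar crossover annulation with acrolein (Fe(acac)3, PhSiH3, EtOH) would then give the ring A hydroxy aldehyde F3: the C4 radical adds to acrolein and the resulting enolate closes by aldol onto the C1 aldehyde, so C3–C4 and C1–C2 again form in one operation. Acid-catalysed dehydration (TsOH, benzene, reflux) would give the enal F4. Decarbonylation with RhCl(PPh3)3 (toluene, reflux) comes back to the route at 12.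

Step 8. O-Triflation of the ketone flanked by the quaternary C10 and the tertiary C8 may be sluggish, and the O-triflyl oxocarbenium ion may rearrange by methyl migration from C10. The fallback sets out from 12. Conjugate reduction with LiBH(s-Bu)3 (THF, −78 °C) generates the C8–C9 enolate regiospecifically, and PhNTf2 traps it as the ring A unsaturated enol triflate F5. Diimide (2-nitrobenzenesulfonylhydrazide, Et3N, CH2Cl2) should then reduce only the disubstituted C1=C2 alkene, coming back to the route at 14.

Step 2. The lithium aldolate may lose formaldehyde by retro-aldol cleavage, formaldehyde may polymerise before it is captured, and the face selectivity in forming the quaternary C10 may be incomplete. The fallback sets out from 3. LDA and TMSCl give the trimethylsilyl dienol ether F6. A Lewis-acid-mediated Mukaiyama aldol with aqueous formaldehyde (Sc(OTf)3, THF/H2O, rt) then forms the same bond under non-basic conditions, coming back to the route at 5.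

Further compounds
F1 | step 5 | 6-[3-hydroxyprop-1-en-2-yl]-1,3-dimethyl-2-oxocyclohex-3-ene-1-carbaldehyde (open form of the lactol) | O=C1C(C)=CC[C@@H](C(=C)CO)[C@]1(C)C=O
F2 | step 5 | 6-[3-acetoxyprop-1-en-2-yl]-1,3-dimethyl-2-oxocyclohex-3-ene-1-carbaldehyde | O=C1C(C)=CC[C@@H](C(=C)COC(C)=O)[C@]1(C)C=O
F3 | step 5 | 19-acetoxy-1-hydroxy-2-formyl-11,12,13,14,15,16-hexanorlabd-7-en-9-one (C1 and C2 epimers) | O=C1C(C)=CC[C@H]2[C@@](C)(COC(C)=O)CC(C=O)C(O)[C@]12C
F4 | step 5 | 19-acetoxy-2-formyl-11,12,13,14,15,16-hexanorlabda-1,7-dien-9-one | O=C1C(C)=CC[C@H]2[C@@](C)(COC(C)=O)CC(C=O)=C[C@]12C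
F5 | step 8 | 19-acetoxy-11,12,13,14,15,16-hexanorlabda-1,8-dien-9-yl trifluoromethanesulfonate | FC(F)(F)S(=O)(=O)OC1=C(C)CC[C@H]2[C@@](C)(COC(C)=O)CC=C[C@]12C
F6 | step 2 | trimethylsilyl dienol ether of 3 | C[Si](C)(C)OC1=C(C)[C@H](C(C)=C)CC=C1C
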